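The readings stem from a simulated flask on assumed constants, and the scatter is random.

- The winter run, which is the very flask asked about followed so far, showed the substrate falling from its first reading, so I began from those readings.

| flask | substrate | coupling partner | second reagent | third reagent | protic impurity | remark | time |
|---|---|---|---|---|---|---|---|
| winter | 12 mM | 36 mM | 24 mM | 14.4 mM | 1.2 mM | the very flask that is asked about, followed so far |  |
| flask | 12 mM | 36.0 mM | 24.0 mM | 14.4 mM | 1.20 mM |  | 50 h |

winter run (percent of the substrate charged)

| time / h | substrate / % | target / % |
|---|---|---|
| 1.50 | 90.4 | 0.3 |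
| 2.50 | 84.8 | 0 |
| 4.00 | 77.1 | 0 |
| 6.00 | 70.8 | 1.4 |
| 8.00 | 63.7 | 0.7 |
| 12.0 | 51.9 | 0 |
| 20.0 | 31.9 | 2.1 |

(standard deviation of a reading: 1 percentage point)

- a reading or a percentage of target counts all its forms, free or not

- amount of substrate in percent of the substrate charged, at 5.0 h, 20 h and 50 h

- From the reading at 20.0 h I took the apparent constant, the natural logarithm of the charge over the fraction left, divided by the elapsed time: 0.0571 h⁻¹, a pseudo-first-order constant that carries the scatter of that reading.
- For the bound from below, I supposed that the reagents held their charge, so that this constant stayed put. The fraction left at 50 h was then 5.75%, and at 5.0 h it was 75.2%.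
- For the bound from above, I took a hard case: each substrate lost took one second reagent, charged at twice the substrate, and the rate followed the second reagent. The ratio of second reagent to substrate then grows exponentially. The reading gave a factor of 2.07 over 20.0 h, and carrying that to 50 h left 8.86%.
- The readings give substrate and target, not the reagents, so I could not tell what share of the loss took second reagent. I therefore committed to the midpoint, 7.30% at 50 h, and kept the reading 31.9% at 20 h.
- The forecast gave 74.5%, 32% and 7%, on this ground: “Second reagent and partner are in excess, so nothing should run out before the substrate does.” Its last value lay inside my bracket, slightly under my midpoint, and its first was lower than mine.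
- The flask gave 74.4%, 32.8% and 7.40%, the last also inside the bracket.

    substrate + coupling partner → intermediate A (k = 2.70 × 10⁻⁴ L mol⁻¹ s⁻¹)
    second reagent + target → over-reaction product (k = 0.00160 L mol⁻¹ s⁻¹)
    coupling partner + target ⇌ idle adduct, settled at all times (K = 1300 L mol⁻¹)
    third reagent + intermediate B → target (k = 0.0120 L mol⁻¹ s⁻¹)
    substrate + second reagent → side product (k = 3.00 × 10⁻⁴ L mol⁻¹ s⁻¹)
    second reagent + intermediate A → intermediate B (k = 6.20 × 10⁻⁵ L mol⁻¹ s⁻¹)
    third reagent + protic impurity → quenched reagent (k = 0.0280 L mol⁻¹ s⁻¹)

- At 10.8 h the rate of substrate loss to intermediate A stood at 1.4 times the rate of loss to side product, and by 50 h the unbound coupling partner was down to 80% of its charge and the unbound second reagent to 76%. Held steady, 0.0571 h⁻¹ gives 0.331% at 100 h, where the substrate stood at 0.737%.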